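**Plan**

- Retrosynthesis: the C1 hydroxyl is removed first (γ-oxygenation of a β,γ-unsaturated ketone). Cutting C5–C13' and C3–C11' then opens the cyclohexene into two molecules of one monomer, 8-epi-xanthatin (Diels–Alder: dienone of one, methylene lactone of the other).
- In the monomer the side chain is cut at C1–C2 (Heck reaction of a C1 enol triflate), the methylene at C11=C13 (Mannich/elimination) and the lactone at O–C8 and C7–C11 (iodolactonisation, Ireland–Claisen of a C9 acetate).
- The remaining cyclohepta-1,5-diene is cut at C5–C6 and C9–C10 into a siloxy vinyldiazoacetate and (E)-1-acetoxybutadiene (carbenoid cyclopropanation, then Cope rearrangement).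
- Forward order of rings: cycloheptadiene (step 3), γ-lactone (steps 4–6), cyclohexene with the spiro centre in the dimerisation (step 12); the C1 hydroxyl comes last (step 13).
- Stereochemistry: C10 and C9 from the chiral dirhodium catalyst and the boat Cope; C9 passes to C7 in the suprafacial Claisen; C8 from the cis iodolactonisation; C5 and C11' from the Diels–Alder; C1 from axial oxygenation anti to H5.

Key step: step 3

Remarks on the chemistry:
- Atom numbers are those of the xanthane skeleton (C1–C15); primed numbers belong to the half that carries the dienone side chain in the target.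
- Assumption: Rh2(S-PTAD)4, dirhodium tetrakis[(S)-(1-adamantyl)(N-phthalimido)acetate], is taken to give the (1R,2S)-cyclopropane; if the sense of induction is the opposite, Rh2(R-PTAD)4 is used and nothing else changes.
- Commercial 1-acetoxybuta-1,3-diene is an E/Z mixture; E-enriched material is preferred. The cyclopropane from the Z isomer is expected not to rearrange at room temperature and to be removed by chromatography.
- tert-Butyl 3-oxopentanoate is taken as a catalogue compound (otherwise one step from Meldrum's acid, propionyl chloride and tert-butanol).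

**Route**

Step 1
Reactants: 1 tert-butyl 3-oxopentanoate
Product: 2 tert-butyl 2-diazo-3-oxopentanoate
Conditions: p-ABSA, Et3N, MeCN, 0 °C → rt
Reagents that add atoms: 4-acetamidobenzenesulfonyl azide (p-ABSA), CC(=O)Nc1ccc(cc1)S(=O)(=O)N=[N+]=[N-]
Why: Regitz diazo transfer to the doubly activated methylene of a β-keto ester is general and leaves the ethyl ketone side untouched.

Step 2
Reactants: 2 tert-butyl 2-diazo-3-oxopentanoate
Product: 3 tert-butyl (Z)-3-[(tert-butyldimethylsilyl)oxy]-2-diazopent-3-enoate
Conditions: TBSOTf, Et3N, CH2Cl2, 0 °C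
Reagents that add atoms: tert-butyldimethylsilyl trifluoromethanesulfonate, CC(C)(C)[Si](C)(C)OS(=O)(=O)C(F)(F)F
Why: Soft enolisation and O-silylation of the α-diazo-β-keto ester gives the silyl enol ether, the Z isomer (methyl cis to the siloxy group) being favoured because it keeps the methyl away from the diazo ester unit (allylic 1,3-strain).

Step 3
Reactants: 3 tert-butyl (Z)-3-[(tert-butyldimethylsilyl)oxy]-2-diazopent-3-enoate; 4 (E)-buta-1,3-dien-1-yl acetate
Product: 6 tert-butyl (3S,4S)-4-acetoxy-2-[(tert-butyldimethylsilyl)oxy]-3-methylcyclohepta-1,5-diene-1-carboxylate, via cis-divinylcyclopropane 5 (not isolated)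
Conditions: Rh2(S-PTAD)4 (1 mol %), 4 (3 equiv), hexanes, slow addition of 3, −20 °C → rt
Reagents that add atoms: none
Why: The rhodium carbenoid formed from 3 by loss of N2 cyclopropanates the unsubstituted terminal alkene of 4 (bonds C5–C6 and C5–C7) with the alkenyl residue cis to the siloxyvinyl group, and the cis-divinylcyclopropane 5 undergoes a [3,3] shift through a boat transition state that makes C9–C10, breaks C5–C7 and leaves the C5=C1 and C7=C8 alkenes. This is the known tandem cyclopropanation/Cope rearrangement (formal (4+3) cycloaddition) of siloxy vinyldiazoacetates with 1,3-dienes under chiral dirhodium tetracarboxylate catalysis. The three-membered ring closes by concerted carbene transfer to the alkene, and the seven-membered ring by sigmatropic ring expansion of that cyclopropane. C10 and C9 arise together: their cis relationship follows from the Z enol ether and the E enol acetate, which put methyl and acetoxy on the outside of the boat, and their absolute configuration from the alkene face selected by the catalyst in the cyclopropanation. The step needs site selectivity for the terminal alkene, which the preference of donor/acceptor carbenoids for monosubstituted alkenes and the stabilisation of developing positive charge by the enol acetate secure, and it needs attack at the carbenoid carbon and not at the vinylogous position, which the hydrocarbon solvent and the substituted vinyl terminus favour.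

Step 4
Reactants: 6 tert-butyl (3S,4S)-4-acetoxy-2-[(tert-butyldimethylsilyl)oxy]-3-methylcyclohepta-1,5-diene-1-carboxylate
Product: 9 2-[(1R,4S)-6-(tert-butoxycarbonyl)-5-[(tert-butyldimethylsilyl)oxy]-4-methylcyclohepta-2,5-dien-1-yl]acetic acid, via silyl ketene acetal 7 (not isolated), via trimethylsilyl ester 8 (not isolated)
Conditions: LiN(i-Pr)2, TMSCl, THF, −78 °C → rt; aq. NH4Cl
Reagents that add atoms: chlorotrimethylsilane, C[Si](C)(C)Cl (its atoms stay in 7 and 8 only)
Why: Ireland–Claisen rearrangement in which the acetate methyl is deprotonated faster than the C10 methine (which lies trans to the ester carbonyl), and the silyl ketene acetal delivers C11 to C7 on the ring face that the C9–O bond occupied, so that the C9 centre is traded for C7 with C11 cis to the C10 methyl.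

Step 5
Reactants: 9 2-[(1R,4S)-6-(tert-butoxycarbonyl)-5-[(tert-butyldimethylsilyl)oxy]-4-methylcyclohepta-2,5-dien-1-yl]acetic acid
Product: 10 tert-butyl (3aR,7R,8S,8aS)-6-[(tert-butyldimethylsilyl)oxy]-8-iodo-7-methyl-2-oxo-3,3a,4,7,8,8a-hexahydro-2H-cyclohepta[b]furan-5-carboxylate
Conditions: I2, NaHCO3, MeCN, 0 °C, dark
Reagents that add atoms: iodine, II
Why: Iodolactonisation in which the carboxylate opens the iodonium ion of the C8=C9 alkene at C8 (5-exo) from the face of its own tether, so the γ-lactone is cis-fused (O8 cis to C11 and to the C10 methyl) with iodine trans at C9, while the electron-poor tetrasubstituted siloxy enoate is left alone.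

Step 6
Reactants: 10 tert-butyl (3aR,7R,8S,8aS)-6-[(tert-butyldimethylsilyl)oxy]-8-iodo-7-methyl-2-oxo-3,3a,4,7,8,8a-hexahydro-2H-cyclohepta[b]furan-5-carboxylate
Product: 11 tert-butyl (3aR,7S,8aR)-6-[(tert-butyldimethylsilyl)oxy]-7-methyl-2-oxo-3,3a,4,7,8,8a-hexahydro-2H-cyclohepta[b]furan-5-carboxylate
Conditions: Bu3SnH (0.3 M), Et3B, air, PhMe, 0 °C → rt
Reagents that add atoms: none
Why: Radical-chain dehalogenation of a secondary iodide, run cold and at high stannane concentration so that the C9 radical is reduced before it can add to the neighbouring enoate, and no stereocentre is touched.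

Step 7
Reactants: 11 tert-butyl (3aR,7S,8aR)-6-[(tert-butyldimethylsilyl)oxy]-7-methyl-2-oxo-3,3a,4,7,8,8a-hexahydro-2H-cyclohepta[b]furan-5-carboxylate
Product: 12 tert-butyl (3S,3aR,7S,8aR)-6-[(tert-butyldimethylsilyl)oxy]-3-[(dimethylamino)methyl]-7-methyl-2-oxo-3,3a,4,7,8,8a-hexahydro-2H-cyclohepta[b]furan-5-carboxylate
Conditions: LiN(i-Pr)2, THF, −78 °C; CH2=NMe2+ I− (Eschenmoser's salt), −78 °C → rt
Reagents that add atoms: N,N-dimethylmethyleneiminium iodide, C=[N+](C)C.[I-]
Why: Mannich reaction of the lactone lithium enolate with the iminium salt installs C13 as a masked methylene, the electrophile being expected on the convex face of the cis-fused lactone, and this C11 centre is erased in step 11.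

Step 8
Reactants: 12 tert-butyl (3S,3aR,7S,8aR)-6-[(tert-butyldimethylsilyl)oxy]-3-[(dimethylamino)methyl]-7-methyl-2-oxo-3,3a,4,7,8,8a-hexahydro-2H-cyclohepta[b]furan-5-carboxylate
Product: 14 (3S,3aR,7S,8aR)-3-[(dimethylamino)methyl]-7-methyloctahydrocyclohepta[b]furan-2,6-dione, via β-keto acid 13 (not isolated)
Conditions: TFA/CH2Cl2 (1:3), H2O (2 equiv), 0 °C → rt; PhMe, 60 °C; aq. NaHCO3
Reagents that add atoms: none
Why: Acidolysis of the silyl enol ether and the tert-butyl ester frees a β-keto acid that decarboxylates on gentle warming, the amine being protected as its ammonium salt and the C10 centre spared because no base is present.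

Step 9
Reactants: 14 (3S,3aR,7S,8aR)-3-[(dimethylamino)methyl]-7-methyloctahydrocyclohepta[b]furan-2,6-dione
Product: 15 (3S,3aR,7S,8aR)-3-[(dimethylamino)methyl]-7-methyl-2-oxo-3,3a,4,7,8,8a-hexahydro-2H-cyclohepta[b]furan-6-yl trifluoromethanesulfonate
Conditions: KN(SiMe3)2, THF, −78 °C; Comins' reagent, −78 °C
Reagents that add atoms: N-(5-chloropyridin-2-yl)bis(trifluoromethanesulfonyl)imide (Comins' reagent), O=S(=O)(N(c1ccc(Cl)cn1)S(=O)(=O)C(F)(F)F)C(F)(F)F
Why: Kinetic enolisation of the ketone at the less hindered C5 methylene (not at the C10 methine and not at the less acidic lactone α-position) followed by O-triflation fixes the C1=C5 double bond without touching C10.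

Step 10
Reactants: 15 (3S,3aR,7S,8aR)-3-[(dimethylamino)methyl]-7-methyl-2-oxo-3,3a,4,7,8,8a-hexahydro-2H-cyclohepta[b]furan-6-yl trifluoromethanesulfonate; 16 but-3-en-2-one
Product: 17 (3S,3aR,7S,8aR)-3-[(dimethylamino)methyl]-7-methyl-6-[(E)-3-oxobut-1-en-1-yl]-3,3a,4,7,8,8a-hexahydrocyclohepta[b]furan-2-one
Conditions: Pd(OAc)2 (5 mol %), PPh3 (10 mol %), Et3N, 16 (5 equiv), DMF, 60 °C
Reagents that add atoms: none
Why: Heck reaction of an enol triflate with an enone (oxidative addition to zerovalent palladium, syn insertion at the terminal carbon, syn β-hydride elimination) gives the E dienone, and the amine mask keeps the future methylene lactone from competing as an acceptor.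

Step 11
Reactants: 17 (3S,3aR,7S,8aR)-3-[(dimethylamino)methyl]-7-methyl-6-[(E)-3-oxobut-1-en-1-yl]-3,3a,4,7,8,8a-hexahydrocyclohepta[b]furan-2-one
Product: 19 8-epi-xanthatin, (3aR,7S,8aR)-7-methyl-3-methylidene-6-[(E)-3-oxobut-1-enyl]-4,7,8,8a-tetrahydro-3aH-cyclohepta[b]furan-2-one, via trimethylammonium iodide 18 (not isolated)
Conditions: MeI, CH2Cl2/MeOH, rt; aq. NaHCO3, rt
Reagents that add atoms: iodomethane, CI (its carbon stays in 18 only)
Why: Quaternisation of the Mannich base and E1cB loss of trimethylamine from the β-ammonio lactone is the standard way to an α-methylene lactone and is mild enough for the dienone.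

Step 12
Reactants: 19 8-epi-xanthatin (two molecules)
Product: 20 Diels–Alder dimer of 8-epi-xanthatin (cyclohexene C1=C2–C3H(acetyl)–C11'–C13'H2–C5H, spiro at C11', 3-H cis to 5-H)
Conditions: PhMe (2 M), BHT (cat.), 110 °C, sealed tube, Ar
Reagents that add atoms: none
Why: Thermal Diels–Alder dimerisation in which the s-cis dienone C5=C1–C2=C3 of one molecule adds to the exocyclic C11'=C13' alkene of a second with the ortho regiochemistry of a 1-acyl diene and an acrylate-type dienophile (C3 to C11', C5 to C13'); the dienophile is approached on the convex face of its cis-fused lactone with the lactone carbonyl endo, which sets the spiro centre C11', bonding at C5 on the face that carries the C10 methyl is what the target requires, and the C3 centre formed alongside is removed in step 13.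

Step 13
Reactants: 20 Diels–Alder dimer of 8-epi-xanthatin
Product: 22 CNP0168949.1 (target), via C1 hydroperoxide 21 (not isolated)
Conditions: O2 (1 atm), DBU (0.5 equiv), MeCN, 0 °C; then PPh3, 0 °C
Reagents that add atoms: dioxygen, O=O
Why: Base-mediated autoxidation of a β,γ-unsaturated ketone, in which DBU removes the doubly activated C3 proton, O2 is taken up at the γ carbon C1 of the extended enolate to give the conjugated γ-hydroperoxy enone and PPh3 reduces the hydroperoxide; the C–O bond should form axially on the cyclohexene, anti to the axial H5, so the six- and seven-membered rings end trans-fused with the hydroxyl cis to the C10 methyl.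

**Compound list**

1 | tert-butyl 3-oxopentanoate | CCC(=O)CC(=O)OC(C)(C)C | starting material
2 | tert-butyl 2-diazo-3-oxopentanoate | CCC(=O)C(=[N+]=[N-])C(=O)OC(C)(C)C | intermediate
3 | tert-butyl (Z)-3-[(tert-butyldimethylsilyl)oxy]-2-diazopent-3-enoate | C/C=C(\O[Si](C)(C)C(C)(C)C)C(=[N+]=[N-])C(=O)OC(C)(C)C | intermediate
4 | (E)-buta-1,3-dien-1-yl acetate | CC(=O)O/C=C/C=C | starting material
5 | tert-butyl (1R,2S)-2-[(E)-2-acetoxyethenyl]-1-[(Z)-1-[(tert-butyldimethylsilyl)oxy]prop-1-en-1-yl]cyclopropane-1-carboxylate | CC(C)(C)OC(=O)[C@]1(/C(O[Si](C)(C)C(C)(C)C)=C/C)C[C@H]1/C=C/OC(C)=O | intermediate (not isolated)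
6 | tert-butyl (3S,4S)-4-acetoxy-2-[(tert-butyldimethylsilyl)oxy]-3-methylcyclohepta-1,5-diene-1-carboxylate (methyl and acetoxy cis) | CC(C)(C)OC(=O)C1=C(O[Si](C)(C)C(C)(C)C)[C@@H](C)[C@@H](OC(C)=O)C=CC1 | intermediate
7 | trimethylsilyl ketene acetal of 6 (C9–O–C(=CH2)–OSiMe3) | CC(C)(C)OC(=O)C1=C(O[Si](C)(C)C(C)(C)C)[C@@H](C)[C@@H](OC(=C)O[Si](C)(C)C)C=CC1 | intermediate (not isolated)
8 | trimethylsilyl ester of acid 9 | CC(C)(C)OC(=O)C1=C(O[Si](C)(C)C(C)(C)C)[C@@H](C)C=C[C@@H](CC(=O)O[Si](C)(C)C)C1 | intermediate (not isolated)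
9 | 2-[(1R,4S)-6-(tert-butoxycarbonyl)-5-[(tert-butyldimethylsilyl)oxy]-4-methylcyclohepta-2,5-dien-1-yl]acetic acid | CC(C)(C)OC(=O)C1=C(O[Si](C)(C)C(C)(C)C)[C@@H](C)C=C[C@@H](CC(=O)O)C1 | intermediate
10 | tert-butyl (3aR,7R,8S,8aS)-6-[(tert-butyldimethylsilyl)oxy]-8-iodo-7-methyl-2-oxo-3,3a,4,7,8,8a-hexahydro-2H-cyclohepta[b]furan-5-carboxylate | CC(C)(C)OC(=O)C1=C(O[Si](C)(C)C(C)(C)C)[C@@H](C)[C@H](I)[C@H]2OC(=O)C[C@H]2C1 | intermediate
11 | tert-butyl (3aR,7S,8aR)-6-[(tert-butyldimethylsilyl)oxy]-7-methyl-2-oxo-3,3a,4,7,8,8a-hexahydro-2H-cyclohepta[b]furan-5-carboxylate | CC(C)(C)OC(=O)C1=C(O[Si](C)(C)C(C)(C)C)[C@@H](C)C[C@H]2OC(=O)C[C@H]2C1 | intermediate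
12 | tert-butyl (3S,3aR,7S,8aR)-6-[(tert-butyldimethylsilyl)oxy]-3-[(dimethylamino)methyl]-7-methyl-2-oxo-3,3a,4,7,8,8a-hexahydro-2H-cyclohepta[b]furan-5-carboxylate | CC(C)(C)OC(=O)C1=C(O[Si](C)(C)C(C)(C)C)[C@@H](C)C[C@H]2OC(=O)[C@H](CN(C)C)[C@H]2C1 | intermediate
13 | (3S,3aR,7S,8aR)-3-[(dimethylamino)methyl]-7-methyl-2,6-dioxooctahydrocyclohepta[b]furan-5-carboxylic acid (C5 epimers/enol) | OC(=O)C1C(=O)[C@@H](C)C[C@H]2OC(=O)[C@H](CN(C)C)[C@H]2C1 | intermediate (not isolated)
14 | (3S,3aR,7S,8aR)-3-[(dimethylamino)methyl]-7-methyloctahydrocyclohepta[b]furan-2,6-dione | O=C1[C@@H](C)C[C@H]2OC(=O)[C@H](CN(C)C)[C@H]2CC1 | intermediate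
15 | (3S,3aR,7S,8aR)-3-[(dimethylamino)methyl]-7-methyl-2-oxo-3,3a,4,7,8,8a-hexahydro-2H-cyclohepta[b]furan-6-yl trifluoromethanesulfonate | FC(F)(F)S(=O)(=O)OC=1[C@@H](C)C[C@H]2OC(=O)[C@H](CN(C)C)[C@H]2CC=1 | intermediate
16 | but-3-en-2-one | CC(=O)C=C | starting material
17 | (3S,3aR,7S,8aR)-3-[(dimethylamino)methyl]-7-methyl-6-[(E)-3-oxobut-1-en-1-yl]-3,3a,4,7,8,8a-hexahydrocyclohepta[b]furan-2-one | CC(=O)/C=C/C=1[C@@H](C)C[C@H]2OC(=O)[C@H](CN(C)C)[C@H]2CC=1 | intermediate
18 | trimethylammonium iodide of 17 (C11–CH2–NMe3+ I−) | CC(=O)/C=C/C=1[C@@H](C)C[C@H]2OC(=O)[C@H](C[N+](C)(C)C)[C@H]2CC=1.[I-] | intermediate (not isolated)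
19 | 8-epi-xanthatin, (3aR,7S,8aR)-7-methyl-3-methylidene-6-[(E)-3-oxobut-1-enyl]-4,7,8,8a-tetrahydro-3aH-cyclohepta[b]furan-2-one | C=C1C(=O)O[C@@H]2C[C@H](C)C(/C=C/C(C)=O)=CC[C@H]12 | intermediate
20 | Diels–Alder dimer of 19 (C1=C2 alkene, 3-H cis to 5-H, spiro lactone at C11') | C=C1C(=O)O[C@@H]2C[C@H](C)C3=C[C@H](C(C)=O)[C@@]4(C[C@@H]3C[C@H]12)C(=O)O[C@@H]1C[C@H](C)C(/C=C/C(C)=O)=CC[C@@H]14 | intermediate
21 | C1 hydroperoxide of the target (C1–OOH, C2=C3) | C=C1C(=O)O[C@@H]2C[C@H](C)[C@@]3(OO)C=C(C(C)=O)[C@@]4(C[C@@H]3C[C@H]12)C(=O)O[C@@H]1C[C@H](C)C(/C=C/C(C)=O)=CC[C@@H]14 | intermediate (not isolated)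
22 | CNP0168949.1 (1-hydroxy Diels–Alder dimer of 8-epi-xanthatin) | C=C1C(=O)O[C@@H]2C[C@H](C)[C@@]3(O)C=C(C(C)=O)[C@@]4(C[C@@H]3C[C@H]12)C(=O)O[C@@H]1C[C@H](C)C(/C=C/C(C)=O)=CC[C@@H]14 | target

**Step count**

Total steps: 13. Longest linear sequence: 13 steps (1 to 22; step 12 uses two molecules of the same intermediate).

**Steps most likely to fail**

1. Step 12 (dimerisation). Two electron-poor π systems must react, so at the temperature needed the methylene lactone may polymerise, the enone may act as dienophile, or facial selectivity at C5 may erode. The face of the diene rests on substrate bias alone and is the least secure stereochemical element of the route. Fallback, from 19 back to 20: the diene is made electron-richer by Luche reduction (NaBH4, CeCl3·7H2O, MeOH, −78 °C) to the C4 carbinol of 8-epi-xanthatin F1 (both C4 epimers are used). This diene should dimerise with its own methylene lactone at lower temperature (PhMe, 60–80 °C) to the bis-carbinol dimer F2. Dess–Martin oxidation of both carbinols (NaHCO3 buffer) then converges on 20.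

2. Step 13 (oxygenation). Site selectivity may be lost because the extended enolate of the lower dienone and the base-sensitive methylene lactone compete, or the C1=C2 alkene may shift into conjugation by proton transfer before oxygen is taken up. Fallback, from 15 and 17 to 22: the two halves are differentiated so that the oxygenation meets one ketone and no free methylene lactone.
   - 15 is quaternised and eliminated (MeI; aq. NaHCO3) to the enol triflate methylene lactone F3, which can only be a dienophile.
   - F3 is heated with 17, which can only be a diene, to give the cross-adduct F4 (amine in the upper half, enol triflate in the lower half).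
   - Oxygenation of the preformed potassium dienolate (KOt-Bu, O2, P(OEt)3, THF, −40 °C) gives the C1 carbinol of the cross-adduct F5.
   - Heck reaction with 16 under the conditions of step 10 gives the amino dienone F6, and MeI then aq. NaHCO3 as in step 11 releases the methylene lactone, which is 22.

3. Step 4 (Ireland–Claisen). The amide base may remove the C10 proton (γ to the ester) or trigger loss of the allylic acetate instead of enolising the acetate. Fallback, from 6 back to 10: the acetate is cleaved reductively (i-Bu2AlH, CH2Cl2, −78 °C) to the C9 allylic alcohol F7. Eschenmoser–Claisen rearrangement with N,N-dimethylacetamide dimethyl acetal (PhMe, 110 °C; no enolate) gives the C7 acetic acid dimethylamide F8 with the same transfer of chirality from C9 to C7. Iodolactonisation of the amide (I2, THF/H2O) then gives 10 directly.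

Further compounds
F1 | step 12 | C4 carbinol of 8-epi-xanthatin (C4 epimers) | C=C1C(=O)O[C@@H]2C[C@H](C)C(/C=C/C(C)O)=CC[C@H]12
F2 | step 12 | bis-carbinol dimer (C4 and C4' epimers) | C=C1C(=O)O[C@@H]2C[C@H](C)C3=C[C@H](C(C)O)[C@@]4(C[C@@H]3C[C@H]12)C(=O)O[C@@H]1C[C@H](C)C(/C=C/C(C)O)=CC[C@@H]14
F3 | step 13 | enol triflate methylene lactone | C=C1C(=O)O[C@@H]2C[C@H](C)C(OS(=O)(=O)C(F)(F)F)=CC[C@H]12
F4 | step 13 | cross-adduct of 17 and F3 | CN(C)C[C@H]1C(=O)O[C@@H]2C[C@H](C)C3=C[C@H](C(C)=O)[C@@]4(C[C@@H]3C[C@H]12)C(=O)O[C@@H]1C[C@H](C)C(OS(=O)(=O)C(F)(F)F)=CC[C@@H]14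
F5 | step 13 | C1 carbinol of the cross-adduct | CN(C)C[C@H]1C(=O)O[C@@H]2C[C@H](C)[C@@]3(O)C=C(C(C)=O)[C@@]4(C[C@@H]3C[C@H]12)C(=O)O[C@@H]1C[C@H](C)C(OS(=O)(=O)C(F)(F)F)=CC[C@@H]14
F6 | step 13 | amino dienone (Mannich base of the target) | CN(C)C[C@H]1C(=O)O[C@@H]2C[C@H](C)[C@@]3(O)C=C(C(C)=O)[C@@]4(C[C@@H]3C[C@H]12)C(=O)O[C@@H]1C[C@H](C)C(/C=C/C(C)=O)=CC[C@@H]14
F7 | step 4 | C9 allylic alcohol, tert-butyl (3S,4S)-2-[(tert-butyldimethylsilyl)oxy]-4-hydroxy-3-methylcyclohepta-1,5-diene-1-carboxylate | CC(C)(C)OC(=O)C1=C(O[Si](C)(C)C(C)(C)C)[C@@H](C)[C@@H](O)C=CC1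
F8 | step 4 | C7 acetic acid dimethylamide | CC(C)(C)OC(=O)C1=C(O[Si](C)(C)C(C)(C)C)[C@@H](C)C=C[C@@H](CC(=O)N(C)C)C1
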